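## Retrosynthetic overview

1. Ferulsinaic acid ⇒ aldehyde‑acid **13** by Wittig isopropylidenation; the aryl ether is already in place.
2. **13** ⇒ cis‑hydrindan‑5‑one **11** by ozonolytic scission of C4–C5 through the Δ4 silyl enol ether. The cyclohexanone ring is a sacrificial tether: C7–C6–C5 become the propanoic acid, C4 becomes the isobutenyl CH, and their cis relationship comes from the cis ring fusion.
3. **11** ⇒ ketone **3**: Mitsunobu etherification with umbelliferone; the C1–CH2O carbon and the C2 methyl come from enol‑triflate carbonylation, convex‑face hydrogenation and C1 epimerisation.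
4. **3** ⇒ (R)‑Hajos–Parrish ketone **1** by cis‑hydrogenation and selective ketalisation. The single stereocentre of **1** controls all four stereocentres of the target.
5. Ring order: no ring is built. The cyclopentane is the five‑membered ring of **1**, the six‑membered ring is cleaved in step 11, and the coumarin is bought intact.

Assumption: (R)‑(−)‑Hajos–Parrish ketone is treated as commercial; otherwise it is two steps from 2‑methylcyclopentane‑1,3‑dione, methyl vinyl ketone and D‑proline.

Convention: bicyclic compounds use Hajos–Parrish (indene) numbering; β is the face of the five‑membered ring that carries the 7a‑methyl group. Atom mapping to the target cyclopentane: C7a → C1 (quaternary), C1 → C2 (CH2OAr), C2 → C3 (CH3), C3 → C4, C3a → C5 (isobutenyl).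

## Route

**Step 1**
Reactants: **1**, (R)‑Hajos–Parrish ketone [(7aR)‑7a‑methyl‑2,3,7,7a‑tetrahydro‑1H‑indene‑1,5(6H)‑dione]
Product: **2**, (3aS,7aR)‑7a‑methylhexahydro‑1H‑indene‑1,5(4H)‑dione (cis‑fused; H‑3a β)
Conditions: H2 (1 atm), 10% Pd/C, EtOAc, rt
Reagents that add atoms: none
Why: Heterogeneous hydrogenation of this enone is known to deliver H to C3a syn to the angular methyl (cis‑hydrindane), which fixes the future isobutenyl/propanoate cis relationship.

**Step 2**
Reactants: **2**
Product: **3**, (3aS,7aR)‑5,5‑(ethylenedioxy)‑7a‑methyloctahydro‑1H‑inden‑1‑one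
Conditions: ethylene glycol (1.1 equiv), p‑TsOH (cat.), PhH, reflux, Dean–Stark
Reagents that add atoms: ethylene glycol, OCCO
Why: Chemoselective acetalisation; the unhindered cyclohexanone reacts much faster than the cyclopentanone next to the quaternary carbon.

**Step 3**
Reactants: **3**
Product: **4**, (3aS,7aR)‑5,5‑(ethylenedioxy)‑2,7a‑dimethyloctahydro‑1H‑inden‑1‑one (C2 epimer mixture)
Conditions: LDA, THF, −78 °C; MeI, −78 → 0 °C
Reagents that add atoms: iodomethane, CI
Why: Kinetic enolate alkylation at C2, the only enolisable position of the C1 ketone; the C2 configuration is irrelevant because C2 becomes sp2 in step 4.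

**Step 4**
Reactants: **4**
Product: **5**, (3aS,7aR)‑5,5‑(ethylenedioxy)‑2,7a‑dimethyl‑3a,4,5,6,7,7a‑hexahydro‑3H‑inden‑1‑yl trifluoromethanesulfonate
Conditions: KHMDS, THF, −78 → 0 °C; PhNTf2, −78 °C → rt
Reagents that add atoms: N‑phenyl‑bis(trifluoromethanesulfonimide), O=S(=O)(N(c1ccccc1)S(=O)(=O)C(F)(F)F)C(F)(F)F
Why: Enol triflate formation; only the C1=C2 enolate can form because C7a is quaternary.

**Step 5**
Reactants: **5**
Product: **6**, methyl (3aS,7aR)‑5,5‑(ethylenedioxy)‑2,7a‑dimethyl‑3a,4,5,6,7,7a‑hexahydro‑3H‑indene‑1‑carboxylate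
Conditions: Pd(OAc)2 (5 mol%), PPh3, CO (1 atm), MeOH, Et3N, DMF, 60 °C
Reagents that add atoms: carbon monoxide, [C-]#[O+]; methanol, CO
Why: Pd‑catalysed methoxycarbonylation of an enol triflate (Cacchi–Ortar), well precedented for steroidal 17‑enol triflates next to a quaternary carbon.

**Step 6**
Reactants: **6**
Product: **7**, methyl (1R,2S,3aS,7aR)‑5,5‑(ethylenedioxy)‑2,7a‑dimethyloctahydro‑1H‑indene‑1‑carboxylate (1β‑CO2Me, 2α‑CH3)
Conditions: H2 (50 bar), 10% Pd/C, MeOH, rt; filter; then NaOMe, MeOH, 65 °C (all‑cis 1α‑ester not isolated)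
Reagents that add atoms: none
Why: Syn hydrogenation from the convex β face (the concave face lies over the axial H‑4/H‑6 of the six‑membered ring) puts the C2 methyl α, and base then epimerises only C1 to the thermodynamic β‑ester, trans to the 2‑methyl.

**Step 7**
Reactants: **7**
Product: **8**, [(1R,2S,3aS,7aR)‑5,5‑(ethylenedioxy)‑2,7a‑dimethyloctahydro‑1H‑inden‑1‑yl]methanol
Conditions: LiAlH4, THF, 0 °C
Reagents that add atoms: none
Why: Hydride reduction of the ester; no stereocentre is affected and the acetal is inert.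

**Step 8**
Reactants: **8**; **9**, umbelliferone (7‑hydroxycoumarin)
Product: **10**, 7‑{[(1R,2S,3aS,7aR)‑5,5‑(ethylenedioxy)‑2,7a‑dimethyloctahydro‑1H‑inden‑1‑yl]methoxy}‑2H‑chromen‑2‑one
Conditions: PPh3, DIAD, THF, 0 → 45 °C
Reagents that add atoms: umbelliferone, Oc1ccc2ccc(=O)oc2c1
Why: Mitsunobu etherification of a primary alcohol with an acidic phenol; the reacting carbon is not a stereocentre.

**Step 9**
Reactants: **10**
Product: **11**, 7‑{[(1R,2S,3aS,7aR)‑2,7a‑dimethyl‑5‑oxooctahydro‑1H‑inden‑1‑yl]methoxy}‑2H‑chromen‑2‑one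
Conditions: 1 M HCl, THF, rt
Reagents that add atoms: water, O
Why: Acid hydrolysis of the dioxolane; the aryl ether and coumarin lactone are acid‑stable.

**Step 10**
Reactants: **11**
Product: **12**, 7‑{[(1R,2S,3aS,7aR)‑2,7a‑dimethyl‑5‑(trimethylsilyloxy)‑2,3,3a,6,7,7a‑hexahydro‑1H‑inden‑1‑yl]methoxy}‑2H‑chromen‑2‑one (Δ4 silyl enol ether)
Conditions: TMSCl, Et3N, DMF, 90 °C (equilibrating conditions)
Reagents that add atoms: chlorotrimethylsilane, C[Si](C)(C)Cl
Why: Thermodynamic silyl enol ether formation (House conditions); enolisation toward the ring fusion (C4) is expected by analogy with cis‑fused 5β‑3‑keto steroids and because it removes the axial H‑4 that clashes with the 2α‑methyl.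

**Step 11**
Reactants: **12**
Product: **13**, 3‑[(1S,2R,3S,5R)‑5‑formyl‑1,3‑dimethyl‑2‑{[(2‑oxo‑2H‑chromen‑7‑yl)oxy]methyl}cyclopentyl]propanoic acid
Conditions: O3 (titrated to Sudan Red 7B end point), CH2Cl2, −78 °C; Me2S; mildly acidic aqueous work‑up
Reagents that add atoms: ozone, [O-][O+]=O
Why: Ozonolysis of a silyl enol ether (Clark–Heathcock cleavage) cuts C4–C5 to give the C5 acid and C4 aldehyde; the electron‑rich enol ether reacts far faster than the electron‑poor coumarin alkene, and no bond to a stereocentre is broken.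

**Step 12**
Reactants: **13**; **14**, isopropyltriphenylphosphonium iodide
Product: **15**, ferulsinaic acid, 3‑[(1R,2R,3S,5S)‑1,3‑dimethyl‑5‑(2‑methylprop‑1‑en‑1‑yl)‑2‑{[(2‑oxo‑2H‑chromen‑7‑yl)oxy]methyl}cyclopentyl]propanoic acid
Conditions: **14** (3 equiv), n‑BuLi, THF, 0 °C; add **13** at −78 °C, warm to 0 °C; H3O+ work‑up
Reagents that add atoms: isopropyltriphenylphosphonium iodide, CC(C)[P+](c1ccccc1)(c1ccccc1)c1ccccc1.[I-]
Why: Wittig olefination with the non‑stabilised isopropylidene ylide (first equivalent forms the carboxylate); addition at low temperature should outrun α‑epimerisation, and the product alkene has no E/Z isomers.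

## Compound list

1 | (R)‑Hajos–Parrish ketone | C[C@@]12CCC(=O)C=C1CCC2=O | starting material
2 | (3aS,7aR)‑cis‑7a‑methylhexahydroindene‑1,5‑dione | C[C@@]12CCC(=O)C[C@@H]1CCC2=O | intermediate
3 | 5‑mono(ethylene acetal) of 2 | C[C@@]12CCC3(OCCO3)C[C@@H]1CCC2=O | intermediate
4 | 2‑methyl ketone (C2 epimers) | C[C@@]12CCC3(OCCO3)C[C@@H]1CC(C)C2=O | intermediate
5 | C1 enol triflate | C[C@@]12CCC3(OCCO3)C[C@@H]1CC(C)=C2OS(=O)(=O)C(F)(F)F | intermediate
6 | unsaturated methyl ester | C[C@@]12CCC3(OCCO3)C[C@@H]1CC(C)=C2C(=O)OC | intermediate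
7 | (1R,2S,3aS,7aR) saturated ester (1β‑CO2Me, 2α‑Me) | C[C@@]12CCC3(OCCO3)C[C@@H]1C[C@H](C)[C@H]2C(=O)OC | intermediate
8 | primary alcohol | C[C@@]12CCC3(OCCO3)C[C@@H]1C[C@H](C)[C@H]2CO | intermediate
9 | umbelliferone | Oc1ccc2ccc(=O)oc2c1 | starting material
10 | umbelliferyl ether acetal | C[C@@]12CCC3(OCCO3)C[C@@H]1C[C@H](C)[C@H]2COc1ccc2ccc(=O)oc2c1 | intermediate
11 | umbelliferyl ether cis‑hydrindan‑5‑one | C[C@@]12CCC(=O)C[C@@H]1C[C@H](C)[C@H]2COc1ccc2ccc(=O)oc2c1 | intermediate
12 | Δ4 trimethylsilyl enol ether | C[C@@]12CCC(O[Si](C)(C)C)=C[C@@H]1C[C@H](C)[C@H]2COc1ccc2ccc(=O)oc2c1 | intermediate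
13 | seco aldehyde‑acid | O=C[C@@H]1C[C@H](C)[C@@H](COc2ccc3ccc(=O)oc3c2)[C@]1(C)CCC(=O)O | intermediate
14 | isopropyltriphenylphosphonium iodide | CC(C)[P+](c1ccccc1)(c1ccccc1)c1ccccc1.[I-] | starting material
15 | ferulsinaic acid | CC(C)=C[C@@H]1C[C@H](C)[C@@H](COc2ccc3ccc(=O)oc3c2)[C@]1(C)CCC(=O)O | target

## Summary

Total step count: 12. Longest linear sequence: 12 steps from **1**; the route is fully linear, with **9** and **14** used as purchased.

Steps most likely to fail, each with a fallback that changes the approach: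

1. **Steps 10–11 (regioselective scission).** The Δ4 versus Δ5 enol ether ratio is argued by analogy, not known for this substrate, and ozone must be stopped before it attacks the coumarin. Fallback: take the regiochemistry from the enone by moving the scission to the start. Cu–H or Rh‑catalysed 1,4‑hydrosilylation of **1** gives the Δ4 silyl enol ether regiospecifically; ozonolysis and Wittig then give the monocyclic isobutenyl keto ester, and the C1/C2 chemistry of steps 3–8 is run on that monocycle (Mg/MeOH instead of H2 to spare the isobutenyl group).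

2. **Step 6 (hydrogenation of the hindered tetrasubstituted enoate).** The alkene may be too hindered for Pd/C, or the facial selectivity may be lower than predicted. Fallback: reduce **6** to the allylic alcohol (DIBAL) and use a cationic Rh or Ir allylic alcohol → aldehyde isomerisation, which delivers H to C2 suprafacially on the convex face. The aldehyde is then equilibrated at C1 and reduced with NaBH4 to reach **8**.

3. **Step 12 (Wittig on the α‑branched aldehyde).** The basic, bulky ylide could epimerise C5 of **13** or attack the coumarin, and the free acid consumes ylide. Fallback: split the olefination. Methylenate the aldehyde (Ph3P=CH2, which is smaller and faster) to the vinyl compound, then install the trisubstituted alkene by cross‑metathesis with 2‑methyl‑2‑butene (Grubbs II), a non‑basic step.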